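**Retrosynthetic overview**
1. Schizolaenone C ⇐ its 7,3′,5′-tris-MOM ether; the last step is acid cleavage of the three acetals.
2. Key disconnection: the side-chain bond C1″–C2″ (ring-A CH2 to the vinylic CH), made by a boron-to-carbon alkenyl shift inside a 2-alkenyl-4H-1,3,2-dioxaborin fused to ring A through O5, B, O and the C6–CH2 carbon.
3. Enabling feature: the C5 hydroxyl of ring A, ortho to C6 and the only free phenol. Its salicyl unit O5–C5–C6–CH2 can open to an o-quinone methide (O5=C5–C6=CH2, stabilised by O7 and O1) while O5 holds boron, so that alkenyl carbon, B, O5, C5, C6 and CH2 form a six-membered transition state.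
4. The dioxaborin ⇐ (2S)-5-hydroxyflavanone + formaldehyde + (E)-alkenylboronic acid (boron-templated ortho-hydroxymethylation at C6); the boronic acid ⇐ 6-methylhept-5-en-2-one via alkyne, carboalumination and vinyl iodide.
5. Ring order: rings A/C (as the chromone) and ring B are bought; C2 is set by Rh-catalysed asymmetric 1,4-addition of the arylboronic acid to the chromone; the only ring made is the temporary dioxaborin (step 9), opened again in step 10.

Key step: step 10

Remark: 5,7-dihydroxychromone, 5-bromoresorcinol and 6-methylhept-5-en-2-one are taken as purchasable.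
Remark: in step 4 the (S)-bisphosphine is assigned to the (2S)-product by the stereochemical model for 2-cyclohexenone (same enone face); the ligand antipode is to be used should the configurational assay indicate otherwise.

**Step 1**
Reactants: 1 5,7-dihydroxy-4H-chromen-4-one
Product: 2 5,7-bis(methoxymethoxy)-4H-chromen-4-one
Conditions: NaH (2.5 equiv), MOMCl (2.5 equiv), DMF, 0 °C → rt
Reagents that add atoms: chloromethyl methyl ether, COCCl
Why: MOM ether formation (Williamson-type O-alkylation); sodium hydride also deprotonates the chelated 5-hydroxyl, so both phenols should be protected.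

**Step 2**
Reactants: 3 5-bromobenzene-1,3-diol
Product: 4 1-bromo-3,5-bis(methoxymethoxy)benzene
Conditions: MOMCl (2.4 equiv), i-Pr2NEt, CH2Cl2, 0 °C → rt
Reagents that add atoms: chloromethyl methyl ether, COCCl
Why: MOM ether formation of both unhindered phenols under amine base.

**Step 3**
Reactants: 4 1-bromo-3,5-bis(methoxymethoxy)benzene
Product: 7 [3,5-bis(methoxymethoxy)phenyl]boronic acid, via aryllithium 5 (not isolated), via lithium aryl(triisopropoxy)borate 6 (not isolated)
Conditions: n-BuLi, THF, −78 °C; B(Oi-Pr)3, −78 °C → rt; dilute HCl to pH 5–6, 0 °C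
Reagents that add atoms: triisopropyl borate, CC(C)OB(OC(C)C)OC(C)C (boron); water, O (the two hydroxyl oxygens)
Why: Bromine–lithium exchange followed by electrophilic borylation and hydrolysis; exchange at −78 °C should outrun MOM-directed ortho-lithiation.

**Step 4**
Reactants: 2 5,7-bis(methoxymethoxy)-4H-chromen-4-one; 7 [3,5-bis(methoxymethoxy)phenyl]boronic acid
Product: 8 (2S)-2-[3,5-bis(methoxymethoxy)phenyl]-5,7-bis(methoxymethoxy)chroman-4-one
Conditions: [RhCl(C2H4)2]2 (2.5 mol %), (S)-MeO-F12-BIPHEP (5.5 mol %), KOH (0.2 equiv), PhMe/H2O, 25 °C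
Reagents that add atoms: none
Why: Hayashi–Miyaura rhodium-catalysed asymmetric 1,4-addition of an arylboronic acid to a chromone: the aryl–rhodium species adds across C2=C3 on the enone face left open by the (S)-ligand and protonolysis of the oxa-π-allyl rhodium releases the flavanone, so C2 is set by the catalyst.

**Step 5**
Reactants: 8 (2S)-2-[3,5-bis(methoxymethoxy)phenyl]-5,7-bis(methoxymethoxy)chroman-4-one
Product: 9 (2S)-2-[3,5-bis(methoxymethoxy)phenyl]-5-hydroxy-7-(methoxymethoxy)chroman-4-one
Conditions: HCl (ca. 0.2 M) in MeOH/THF, 0 °C, stopped at mono-cleavage; NaHCO3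
Reagents that add atoms: none
Why: Acid-catalysed acetal methanolysis that should be selective for the peri 5-O-MOM group, since the C4 carbonyl assists its cleavage and hydrogen-bonds the freed phenol; the acidic medium does not open ring C, so C2 is retained.

**Step 6**
Reactants: 10 6-methylhept-5-en-2-one
Product: 12 6-methylhept-5-en-1-yne, via enol phosphate 11 (not isolated)
Conditions: LDA (1.05 equiv), THF, −78 °C; ClP(O)(OEt)2, → rt; LDA (2.3 equiv), −78 °C → rt; H2O
Reagents that add atoms: none
Why: Negishi one-flask conversion of a methyl ketone into a terminal alkyne by kinetic enolate O-phosphorylation and base-induced elimination of diethyl phosphate.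

**Step 7**
Reactants: 12 6-methylhept-5-en-1-yne
Product: 14 (1E)-1-iodo-2,6-dimethylhepta-1,5-diene, via alkenylalane 13 (not isolated)
Conditions: Me3Al (2 equiv), Cp2ZrCl2 (0.25 equiv), CH2Cl2, 0 °C → rt; I2, THF, −30 → 0 °C
Reagents that add atoms: trimethylaluminium, C[Al](C)C; iodine, II
Why: Negishi zirconium-catalysed carboalumination adds Me–Al syn across the alkyne with aluminium at the terminus, which fixes the E geometry, and iodinolysis of the C–Al bond proceeds with retention.

**Step 8**
Reactants: 14 (1E)-1-iodo-2,6-dimethylhepta-1,5-diene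
Product: 17 [(1E)-2,6-dimethylhepta-1,5-dien-1-yl]boronic acid, via alkenyllithium 15 (not isolated), via lithium alkenyl(triisopropoxy)borate 16 (not isolated)
Conditions: t-BuLi (2.1 equiv), Et2O, −78 °C; B(Oi-Pr)3, −78 °C → rt; dilute HCl to pH 5, 0 °C
Reagents that add atoms: triisopropyl borate, CC(C)OB(OC(C)C)OC(C)C (boron); water, O (the two hydroxyl oxygens)
Why: Iodine–lithium exchange with retention of olefin geometry, electrophilic borylation and hydrolysis.

**Step 9**
Reactants: 9 (2S)-2-[3,5-bis(methoxymethoxy)phenyl]-5-hydroxy-7-(methoxymethoxy)chroman-4-one; 17 [(1E)-2,6-dimethylhepta-1,5-dien-1-yl]boronic acid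
Product: 18 (2S)-flavanone 9 in which O5 and a new C6–CH2–O group are bridged by boron carrying the (1E)-2,6-dimethylhepta-1,5-dien-1-yl group (a 2-alkenyl-4H-1,3,2-dioxaborin fused to ring A at C5/C6); used without chromatography
Conditions: (CH2O)n (3 equiv), EtCO2H (0.2 equiv), benzene, 80 °C, Dean–Stark (or 4 Å MS)
Reagents that add atoms: paraformaldehyde (as formaldehyde), C=O
Why: Nagata boronic-acid-templated ortho-hydroxymethylation: the aryl boronate formed at the only free phenol (O5) delivers formaldehyde through a six-membered transition state to its single free ortho carbon C6 and the diol is trapped as the cyclic boronate, while C8 and ring B carry no free hydroxyl and C2 is not touched.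

**Step 10**
Reactants: 18 the 2-alkenyl-4H-1,3,2-dioxaborin fused to ring A
Product: 21 (2S)-2-[3,5-bis(methoxymethoxy)phenyl]-6-[(2E)-3,7-dimethylocta-2,6-dien-1-yl]-5-hydroxy-7-(methoxymethoxy)chroman-4-one, via o-quinone methide boronate complex 19 (not isolated), via aryl borate 20 (not isolated)
Conditions: rac-3,3′-Br2-BINOL (20 mol %), H2O (2 equiv), PhMe (0.02 M), 45 °C; then pH 7 buffer
Reagents that add atoms: none
Why: Proposed new method: water (or the biphenol) adds to boron of 18 to give a tetracoordinate boronate, the benzylic C–O bond ionises with electron release from O7, O1 and O5 to the boron-bound o-quinone methide 19 (O5=C5–C6=CH2, boron on O5), and the alkenyl group shifts with its bonding pair from boron to the exocyclic CH2 through a six-membered chair transition state (alkenyl C, B, O5, C5, C6, CH2), which rearomatises ring A to borate 20 and after hydrolysis gives 21. The closest known reaction types are the Petasis borono-Mannich transfer of alkenyl groups from phenoxide-bound boronates to salicylaldehyde-derived iminium ions, the biphenol-catalysed addition of alkenylboronates to o-quinone methides, and the Lewis-acid opening of 2-aryl-4H-1,3,2-benzodioxaborins to o-quinone methides; new is that the boron atom that templated the CH2 group also delivers the alkenyl group intramolecularly. No ring is closed: the temporary 1,3,2-dioxaborin ring is opened and its boron leaves as boric acid. No stereocentre is formed; C2 is remote and untouched under these near-neutral conditions, and the E geometry of the C2″=C3″ olefin should be carried over because the sp2 carbon migrates with retention in a concerted transfer. The step needs site selectivity (C6, not C8), which the O5/C6 tether fixes, and intramolecular transfer ahead of o-quinone methide oligomerisation or protodeboronation, which the position of boron on O5, the s-cis geometry locked by ring A and dilution should secure.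

**Step 11**
Reactants: 21 (2S)-2-[3,5-bis(methoxymethoxy)phenyl]-6-[(2E)-3,7-dimethylocta-2,6-dien-1-yl]-5-hydroxy-7-(methoxymethoxy)chroman-4-one
Product: 22 Schizolaenone C, (2S)-2-(3,5-dihydroxyphenyl)-6-[(2E)-3,7-dimethylocta-2,6-dien-1-yl]-5,7-dihydroxychroman-4-one
Conditions: 3 M aq. HCl/MeOH (1:10), 45 °C, monitored
Reagents that add atoms: none
Why: Acid-catalysed cleavage of the three MOM acetals with transfer of CH2 to methanol; conditions of this kind are used for geranylated flavanones and should leave C2 and the E olefin unchanged.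

**Compound list**
1 | 5,7-dihydroxy-4H-chromen-4-one | O=c1ccoc2cc(O)cc(O)c12 | starting material
2 | 5,7-bis(methoxymethoxy)-4H-chromen-4-one | O=c1ccoc2cc(OCOC)cc(OCOC)c12 | intermediate
3 | 5-bromobenzene-1,3-diol | Oc1cc(O)cc(Br)c1 | starting material
4 | 1-bromo-3,5-bis(methoxymethoxy)benzene | COCOc1cc(Br)cc(OCOC)c1 | intermediate
5 | [3,5-bis(methoxymethoxy)phenyl]lithium | COCOc1cc([Li])cc(OCOC)c1 | intermediate (not isolated)
6 | lithium [3,5-bis(methoxymethoxy)phenyl]tri(propan-2-yloxy)borate | COCOc1cc(cc(OCOC)c1)[B-](OC(C)C)(OC(C)C)OC(C)C.[Li+] | intermediate (not isolated)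
7 | [3,5-bis(methoxymethoxy)phenyl]boronic acid | COCOc1cc(cc(OCOC)c1)B(O)O | intermediate
8 | (2S)-2-[3,5-bis(methoxymethoxy)phenyl]-5,7-bis(methoxymethoxy)chroman-4-one | O=C1C[C@@H](c2cc(OCOC)cc(OCOC)c2)Oc2cc(OCOC)cc(OCOC)c21 | intermediate
9 | (2S)-2-[3,5-bis(methoxymethoxy)phenyl]-5-hydroxy-7-(methoxymethoxy)chroman-4-one | O=C1C[C@@H](c2cc(OCOC)cc(OCOC)c2)Oc2cc(OCOC)cc(O)c21 | intermediate
10 | 6-methylhept-5-en-2-one | CC(C)=CCCC(C)=O | starting material
11 | diethyl 6-methylhepta-1,5-dien-2-yl phosphate | CC(C)=CCCC(=C)OP(=O)(OCC)OCC | intermediate (not isolated)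
12 | 6-methylhept-5-en-1-yne | CC(C)=CCCC#C | intermediate
13 | [(1E)-2,6-dimethylhepta-1,5-dien-1-yl]dimethylalane | CC(C)=CCC/C(C)=C/[Al](C)C | intermediate (not isolated)
14 | (1E)-1-iodo-2,6-dimethylhepta-1,5-diene | CC(C)=CCC/C(C)=C/I | intermediate
15 | [(1E)-2,6-dimethylhepta-1,5-dien-1-yl]lithium | CC(C)=CCC/C(C)=C/[Li] | intermediate (not isolated)
16 | lithium [(1E)-2,6-dimethylhepta-1,5-dien-1-yl]tri(propan-2-yloxy)borate | CC(C)=CCC/C(C)=C/[B-](OC(C)C)(OC(C)C)OC(C)C.[Li+] | intermediate (not isolated)
17 | [(1E)-2,6-dimethylhepta-1,5-dien-1-yl]boronic acid | CC(C)=CCC/C(C)=C/B(O)O | intermediate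
18 | (2S)-flavanone with O5–B[(1E)-2,6-dimethylhepta-1,5-dien-1-yl]–O–CH2–C6 bridge (2-alkenyl-4H-1,3,2-dioxaborin fused to ring A), 7-OMOM, 3′,5′-bis-OMOM | O=C1C[C@@H](c2cc(OCOC)cc(OCOC)c2)Oc2cc(OCOC)c3c(c21)OB(/C=C(\C)CCC=C(C)C)OC3 | intermediate
19 | o-quinone methide of ring A (O5=C5, C6=CH2) with O5 bound to B(OH)2[(1E)-2,6-dimethylhepta-1,5-dien-1-yl] | O=C1C[C@@H](c2cc(OCOC)cc(OCOC)c2)OC2=C1C(=[O+][B-](O)(O)/C=C(\C)CCC=C(C)C)C(=C)C(OCOC)=C2 | intermediate (not isolated)
20 | 5-O-dihydroxyboryl derivative of 21 (aryl borate) | O=C1C[C@@H](c2cc(OCOC)cc(OCOC)c2)Oc2cc(OCOC)c(C/C=C(\C)CCC=C(C)C)c(OB(O)O)c21 | intermediate (not isolated)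
21 | (2S)-2-[3,5-bis(methoxymethoxy)phenyl]-6-[(2E)-3,7-dimethylocta-2,6-dien-1-yl]-5-hydroxy-7-(methoxymethoxy)chroman-4-one | O=C1C[C@@H](c2cc(OCOC)cc(OCOC)c2)Oc2cc(OCOC)c(C/C=C(\C)CCC=C(C)C)c(O)c21 | intermediate
22 | Schizolaenone C | CC(C)=CCC/C(C)=C/Cc1c(O)cc2c(c1O)C(=O)C[C@@H](c1cc(O)cc(O)c1)O2 | target

**Step count**
Total: 11 steps. Longest linear sequence: 7 steps (steps 2, 3, 4, 5, 9, 10, 11, from 5-bromobenzene-1,3-diol).

**Steps most likely to fail**

Step 10 (Proposed new method). The o-quinone methide may be intercepted intermolecularly (attack by the electron-rich ring B or by C8 of a second molecule, leading to oligomers), or the alkenyl–boron bond may be protonated before the alkenyl group is transferred. The fallback sets out from 18 and returns at 21, using known chemistry throughout. Transesterification of 18 with pinacol (THF, rt) should release the salicyl alcohol (2S)-2-[3,5-bis(methoxymethoxy)phenyl]-5-hydroxy-6-(hydroxymethyl)-7-(methoxymethoxy)chroman-4-one F1. Methyl chloroformate with pyridine and DMAP (CH2Cl2, −20 → 0 °C) should convert F1 into the 5-O,6-CH2-O-bis(methyl carbonate) F2. A palladium-catalysed Suzuki–Miyaura coupling of the benzylic carbonate with boronic acid 17 ([Pd(η3-C3H5)(cod)]BF4, DPPPent, DMF, 80 °C; oxidative addition to an η3-benzylpalladium species, with the methoxide released on decarboxylation activating boron, so no external base is needed) should give the 5-O-methoxycarbonyl-6-geranyl flavanone F3. The aryl carbonate is then removed with NaHCO3 in MeOH at rt to give 21.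

Step 9. The strongly chelated 5-hydroxyl may fail to engage the boronic acid, so that formaldehyde reacts untemplated at C8 or on ring B, or condenses at C3. The fallback sets out from 9 and returns at 18. Electrophilic iodination ortho to the free 5-hydroxyl (BnMe3N+ ICl2−, CaCO3, CH2Cl2/MeOH, rt; regioselective 6-iodination of 5-hydroxy-7-alkoxy flavonoids) should give (2S)-2-[3,5-bis(methoxymethoxy)phenyl]-5-hydroxy-6-iodo-7-(methoxymethoxy)chroman-4-one F4. A Kosugi–Migita–Stille hydroxymethylation with (tributylstannyl)methanol (Pd(PPh3)4, dioxane, 80 °C) should give the hydroxymethyl compound F1, the same compound as in the fallback for step 10. Esterification of its diol unit with 17 (PhMe, 4 Å MS, rt) gives 18.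

Step 4. Insertion at the peri-substituted chromone may be slow, and base-induced opening and reclosure of ring C in the product may erode enantiopurity. The fallback sets out from 2 and 7 and returns at 8. The addition is run with an achiral catalyst ([Rh(OH)(cod)]2, dioxane/H2O, 40 °C) to give racemic 2-[3,5-bis(methoxymethoxy)phenyl]-5,7-bis(methoxymethoxy)chroman-4-one F5. The enantiomers are then separated by preparative chiral SFC on an amylose carbamate phase, and the (2S)-enantiomer is 8.

**Further compounds**
F1 | step 10 | (2S)-2-[3,5-bis(methoxymethoxy)phenyl]-5-hydroxy-6-(hydroxymethyl)-7-(methoxymethoxy)chroman-4-one | O=C1C[C@@H](c2cc(OCOC)cc(OCOC)c2)Oc2cc(OCOC)c(CO)c(O)c21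
F2 | step 10 | (2S)-2-[3,5-bis(methoxymethoxy)phenyl]-5-(methoxycarbonyloxy)-6-[(methoxycarbonyloxy)methyl]-7-(methoxymethoxy)chroman-4-one | O=C1C[C@@H](c2cc(OCOC)cc(OCOC)c2)Oc2cc(OCOC)c(COC(=O)OC)c(OC(=O)OC)c21
F3 | step 10 | (2S)-2-[3,5-bis(methoxymethoxy)phenyl]-6-[(2E)-3,7-dimethylocta-2,6-dien-1-yl]-5-(methoxycarbonyloxy)-7-(methoxymethoxy)chroman-4-one | O=C1C[C@@H](c2cc(OCOC)cc(OCOC)c2)Oc2cc(OCOC)c(C/C=C(\C)CCC=C(C)C)c(OC(=O)OC)c21
F4 | step 9 | (2S)-2-[3,5-bis(methoxymethoxy)phenyl]-5-hydroxy-6-iodo-7-(methoxymethoxy)chroman-4-one | O=C1C[C@@H](c2cc(OCOC)cc(OCOC)c2)Oc2cc(OCOC)c(I)c(O)c21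
F5 | step 4 | rac-2-[3,5-bis(methoxymethoxy)phenyl]-5,7-bis(methoxymethoxy)chroman-4-one | O=C1CC(c2cc(OCOC)cc(OCOC)c2)Oc2cc(OCOC)cc(OCOC)c21
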